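Starting complex leaves the ochre flask at 0.107 h⁻¹ of its charge over the first 5.00 h, but at 0.00960 h⁻¹ from then until 15.0 h, which is slower. Here is what stands and what is asked.

common to all: starting complex 0.30 M
- ochre: incoming ligand 0.21 M; leaving ligand 0.30 M; temperature 90 °C; the very flask that is asked about, followed so far
- blue: incoming ligand 0.10 M; leaving ligand 0.30 M; temperature 75 °C; run made earlier
- flask: incoming ligand 0.210 M; leaving ligand 0.300 M; temperature 90 °C; time 5.0 d

| run | time / h | complex with two exchanged / % | starting complex / % |
|---|---|---|---|
| ochre | 5.00 | 10.3 | 46.4 |
| ochre | 15.0 | 15.9 | 36.8 |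
| ochre | 25.0 | 16.7 | 34.4 |
| ochre | 40.0 | 15.8 | 36.1 |
| ochre | 60.0 | 15.4 | 35.6 |
| ochre | 72.0 | 16.0 | 33.8 |
| blue | 0.333 | 0.3 | 90.9 |
| blue | 1.00 | 0 | 84.5 |
| blue | 2.00 | 1.8 | 76.5 |
| blue | 3.00 | 0.4 | 72.4 |
| blue | 4.00 | 0 | 69.8 |
| blue | 5.00 | 0 | 65.0 |

(scatter of a reading: 1 percentage point)

- Thursday's: at 5.0 d raise the temperature by 10 K, then wait 40 h
- Saturday's: change nothing and wait 40 h more
- Sunday's: at 5.0 d add incoming ligand, 100% of the amount charged, then wait 40 h
- Monday's: at 5.0 d take out 90% of the complex with two exchanged then present, then wait 40 h

- what is taken out of complex with two exchanged is counted as made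
- the numbers in the tables scatter with a standard deviation of 1 percentage point
- additions bring no volume worth counting

- complex with two exchanged, in percent of the starting complex first charged, at 5.0 d
- what to do for the largest gain in complex with two exchanged; "none" if nothing gains more than 2 percentage points (Thursday's / Saturday's / Sunday's / Monday's / none)
- complex with two exchanged present, with what was taken out counted in, in percent of the starting complex first charged, after Sunday's
- complex with two exchanged present, with what was taken out counted in, in percent of the starting complex first charged, after Monday's

The rate has dropped by a factor of 11.2. Starting complex itself, judged by its mean level in each span, gives a factor of 1.76. I put the larger remaining factor of 6.35 on incoming ligand being used up and on the way back, which these readings cannot separate. From 25.0 h on, complex with two exchanged stays within the scatter of 1 percentage point, so the slowing has reached a stop well before 5.0 d, and I read 16.0% for the ochre flask.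

To see what the stop means I count turnovers. Each exchange uses one incoming ligand, so the turnover budget, the exchanges paid for per starting complex charged, c(incoming ligand) over c(starting complex), is 0.700, and incoming ligand is the limiting reagent. Complex with two exchanged costs two turnovers, so its ceiling is 35.0%. If all the lost starting complex had exchanged, the readings at 72.0 h would cost 82.2% of the starting complex charged, more than the budget of 70.0%. So the budget of 0.700 can be fully spent at the stop, with some complex in a form that costs nothing, and I take the stop for that. Sunday's then raises the budget to 1.40 and the ceiling to 70.0%, while Monday's adds no incoming ligand, so with what is taken out counted in I expect it to stay near 16.0%. Thursday's and Saturday's add no incoming ligand either, so I choose Sunday's.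

The forecast gives 16% now, Sunday's as best, 38% after Sunday's and 22% after Monday's, reading the plateau as “so 5.0 d is equilibrium and waiting gains nothing”. On Monday's we part.

The flask gives 16.7% at 5.0 d, and Sunday's is best, gaining 35 points to reach 52.1%, while Monday's gains 0 points and stays at 16.7%.

complex with one exchanged + incoming ligand ⇌ leaving ligand + complex with two exchanged (K = 0.270, k = 6.40 × 10⁻⁴ M⁻¹ s⁻¹, Ea = 93.0 kJ mol⁻¹, ΔH = 13.0 kJ mol⁻¹); leaving ligand → by-product carried off (k = 1.60 × 10⁻⁴ s⁻¹, Ea = 123 kJ mol⁻¹); starting complex + incoming ligand ⇌ leaving ligand + complex with one exchanged (K = 0.540, k = 0.00160 M⁻¹ s⁻¹, Ea = 74.0 kJ mol⁻¹, ΔH = −17.0 kJ mol⁻¹); starting complex ⇌ dormant form (K = 0.340, k = 1.30 × 10⁻⁴ s⁻¹, Ea = 118 kJ mol⁻¹, ΔH = −22.0 kJ mol⁻¹); (constants at 90 °C) At 120 h this flask holds 0% of its incoming ligand, and complex with one exchanged plus twice complex with two exchanged counts 0.700 turnovers against the budget of 0.700. The neighbour, like this flask but charged with 0.36 M of incoming ligand, has a budget of 1.20 and a ceiling of 60.0%. In that neighbour incoming ligand ends at 0%, the same count gives 1.20, and complex with two exchanged reaches 41.3%.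

(The runs were generated by integration for substances that don't exist, noise included.)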